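**Plan**

1. Labdane numbering and α/β descriptors (C20 on C10 = β) are used for the target and the bicyclic intermediates: ring A = C1–C5/C10, ring B = C5–C10, C17 = methyl on C8, side chain C11–C16.
2. Retrosynthesis: remove the acetate; cut the butenolide arm at C12=C13 (cross-metathesis with α-methylene-γ-butyrolactone) and at C11–C12 (vinyl opening of a 9α,11-epoxide) back to a C9 ketone; then cut ring B at C8–C9 and C5–C6 into the ring A keto aldehyde 8 (C9 = CHO on the quaternary C10, C5 = ring carbonyl) and 3-bromobutanenitrile (C8 with C17, C7, C6≡N).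
3. Enabling feature: ring B carries oxygen at C6 and C9, para to each other, and each of the two bonds ends at one of these carbons. C5 lies between the quaternary C4 and C10 and can enter only as a carbonyl-derived carbon. So C9 (aldehyde), C5 (ketone) and C6 (nitrile) are all electrophiles, and one reductant, SmI2, makes both bonds: alkylsamarium C8 onto C9, then ketyl C5 onto C6.
4. Forward order: ring A is bought (2,2,6-trimethylcyclohexanone) and given its quaternary C10; ring B is closed onto it by the reductive [3+3] annulation; the helper oxygen at C5 is removed; the side chain is grown from the C9 ketone; the acetate goes on last.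
5. Stereochemistry: C10 from the ligand-controlled decarboxylative allylation; C5 and C8 by base equilibration next to the C6 and C9 ketones (trans fusion, equatorial C17); C6 by hydride delivery to the α face; C9 by α-face epoxidation anti to C20, then opening at C11.

Key step: step 5

Assumption: 3-bromobutanenitrile is taken as a catalogue compound and is used as the racemate, because C8 is equilibrated in step 7.

**Route**

Step 1
Reactants: 1 2,2,6-trimethylcyclohexan-1-one; 2 allyl chloroformate
Product: 4 allyl 2,6,6-trimethylcyclohex-1-en-1-yl carbonate, via lithium enolate 3 (not isolated)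
Conditions: LiN(SiMe3)2, THF, 0 °C; then 2, −78 °C
Reagents that add atoms: none
Why: The ketone has α-hydrogens only at C10, so LiN(SiMe3)2 gives a single tetrasubstituted enolate whose oxygen is acylated by the chloroformate (enolate O-acylation to an allyl enol carbonate); no stereocentre is formed.

Step 2
Reactants: 4 allyl 2,6,6-trimethylcyclohex-1-en-1-yl carbonate
Product: 5 (R)-2-allyl-2,6,6-trimethylcyclohexan-1-one
Conditions: Pd2(dba)3 (2.5 mol %), (R)-t-BuPHOX [(R)-4-tert-butyl-2-(2-diphenylphosphinophenyl)-4,5-dihydrooxazole] (6 mol %), THF, 25 °C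
Reagents that add atoms: none
Why: Decarboxylative asymmetric Tsuji–Trost allylation: zerovalent palladium ionizes the allyl carbonate, CO2 is lost, and enolate and allyl group recombine at C10 inside the chiral pocket of the phosphinooxazoline ligand, whose (R) enantiomer is expected to give the (R) quaternary centre (the (S) ligand gives the (S) series with 2-methylcyclohexanone-derived enol carbonates).

Step 3
Reactants: 5 (R)-2-allyl-2,6,6-trimethylcyclohexan-1-one
Product: 6 (R)-2,2,6-trimethyl-6-[(E)-prop-1-enyl]cyclohexan-1-one
Conditions: RuHCl(CO)(PPh3)3 (5 mol %), toluene, 110 °C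
Reagents that add atoms: none
Why: Ruthenium hydride catalysed alkene isomerization (hydrometalation and β-hydride elimination) moves the terminal double bond one position inward and stops there because C10 is quaternary, so the stereocentre is untouched.

Step 4
Reactants: 6 (R)-2,2,6-trimethyl-6-[(E)-prop-1-enyl]cyclohexan-1-one
Product: 8 (R)-1,3,3-trimethyl-2-oxocyclohexane-1-carbaldehyde, via ozonide 7 (not isolated)
Conditions: O3, CH2Cl2, −78 °C; then Me2S, −78 → 25 °C
Reagents that add atoms: ozone ([O-][O+]=O)
Why: Ozonolysis with reductive work-up cleaves the propenyl double bond and leaves C9 as an aldehyde on the quaternary C10, which cannot enolize and so cannot racemize.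

Step 5
Reactants: 8 (R)-1,3,3-trimethyl-2-oxocyclohexane-1-carbaldehyde; 9 3-bromobutanenitrile
Product: 13 5,9-dihydroxy-4,4,8,10β-tetramethyldecalin-6-one (diastereomer mixture at C5/C8/C9), via alkylsamarium reagent 10 (not isolated), via hydroxy keto nitrile 11 (not isolated), via hydroxy imine 12 (not isolated)
Conditions: 9 (1.5 equiv), SmI2 (3.3 equiv), HMPA, THF, 25 °C, 10 min; then 8, −78 → 0 °C; then SmI2 (3 equiv), visible light, 25 °C; 1 M HCl
Reagents that add atoms: water (O)
Why: Proposed new method: two electrons from SmI2 convert bromide 9 into the secondary alkylsamarium 10, which adds through C8 to the neopentyl aldehyde carbon C9 of 8 (first bond, samarium alkoxide of 11), and a second charge of SmI2 under irradiation then reduces the only carbonyl left, the C5 ketone, to its ketyl, which attacks the nitrile carbon C6 (second bond); the iminyl radical is reduced to the samarium imide of 12 and aqueous acid hydrolyses it to the C6 ketone of 13. The closest known reaction types are the samarium Barbier (samarium Grignard) addition of alkyl halides to carbonyl compounds and the SmI2-promoted reductive ketone–nitrile cyclization to α-hydroxy ketones, and sequencing two SmI2 reactions in one flask is established, but this pairing as an intermolecular-then-intramolecular [3+3] annulation is not. Ring B is closed in the second event in the 6-exo-dig mode, the ketyl carbon C5 attacking the nitrile carbon C6 with nitrogen outside the ring. The new centres C5, C8 and C9 need no control at this stage and a diastereomer mixture is carried on, because the C5 hydroxyl is removed in step 6, C9 becomes a ketone in step 7, and C5 and C8 are then equilibrated next to the C6 and C9 carbonyls against the fixed C10. The selectivity needed is site selectivity (C8 to the aldehyde and not to the ketone or a nitrile; no pinacol coupling of the aldehyde; ketyl formation only at C5), and it is secured by pre-forming 10 so that no free divalent samarium meets the aldehyde, by the shielding of the C5 carbonyl between the quaternary C4 and C10, and by C9 being an alkoxide when the ketyl is made.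

Step 6
Reactants: 13 5,9-dihydroxy-4,4,8,10β-tetramethyldecalin-6-one
Product: 14 9-hydroxy-4,4,8,10β-tetramethyldecalin-6-one (diastereomer mixture at C5/C8/C9)
Conditions: SmI2 (2.5 equiv), MeOH, THF, −78 → 0 °C
Reagents that add atoms: none
Why: Reductive cleavage of an α-hydroxy ketone by SmI2: the C6 ketyl expels the C5 oxygen, a second electron gives the samarium enolate and methanol protonates C5, whose configuration is left open and is fixed in step 7.

Step 7
Reactants: 14 9-hydroxy-4,4,8,10β-tetramethyldecalin-6-one
Product: 16 4,4,8α,10β-tetramethyl-5α-decalin-6,9-dione, via dione epimer mixture 15 (not isolated)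
Conditions: Dess–Martin periodinane, CH2Cl2, 25 °C; crude, then NaOMe (cat.), MeOH, 50 °C
Reagents that add atoms: none
Why: Dess–Martin oxidation turns the hindered secondary C9 carbinol into the ketone, and methoxide then equilibrates C5 and C8 through the C6 and C9 enolates to the most stable isomer, the trans-fused decalin with equatorial 8α-methyl (an axial 8β-methyl would be syn-diaxial to C20), so C5 and C8 are set by thermodynamic control from C10.

Step 8
Reactants: 16 4,4,8α,10β-tetramethyl-5α-decalin-6,9-dione
Product: 17 6β-hydroxy-4,4,8α,10β-tetramethyl-5α-decalin-9-one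
Conditions: NaBH4 (1 equiv), MeOH/CH2Cl2, −40 °C
Reagents that add atoms: none
Why: Borohydride reduction is expected at the C6 carbonyl, which has a CH2 neighbour, before the C9 carbonyl flanked by the quaternary C10 and the C8 methine, and hydride should enter from the α face because the β face of C6 is closed by the syn-axial C20 and 4β methyl groups, which gives the axial 6β alcohol.

Step 9
Reactants: 17 6β-hydroxy-4,4,8α,10β-tetramethyl-5α-decalin-9-one
Product: 18 4,4,8α,10β-tetramethyl-9-methylene-5α-decalin-6β-ol
Conditions: Ph3PCH3Br, KOtBu (excess), toluene, 100 °C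
Reagents that add atoms: methyltriphenylphosphonium bromide (C[P+](c1ccccc1)(c1ccccc1)c1ccccc1.[Br-])
Why: Wittig methylenation with excess ylide generated by KOtBu in hot toluene, conditions used for hindered ketones, converts the C9 carbonyl into the exocyclic alkene while the 6-hydroxyl is carried as its alkoxide, and enolization toward C8 is harmless because the equatorial 8α-methyl is the stable arrangement.

Step 10
Reactants: 18 4,4,8α,10β-tetramethyl-9-methylene-5α-decalin-6β-ol
Product: 19 9α,11-epoxy-4,4,8α,10β-tetramethyl-9-methyl-5α-decalin-6β-ol (spiro-epoxide of 18, oxygen on the α face, C11 β)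
Conditions: mCPBA, NaHCO3, CH2Cl2, 0 °C
Reagents that add atoms: mCPBA (OOC(=O)c1cccc(Cl)c1)
Why: Prilezhaev epoxidation of the exocyclic alkene should occur from the α face, anti to the axial C20 methyl on the neighbouring C10, which places the oxygen 9α and C11 9β and so sets the C9 configuration.

Step 11
Reactants: 19 9α,11-epoxide
Product: 20 9β-allyl-4,4,8α,10β-tetramethyl-5α-decalin-6β,9α-diol
Conditions: CH2=CHMgBr (4 equiv), CuI (20 mol %), THF, −30 → 0 °C; H2O
Reagents that add atoms: vinylmagnesium bromide (C=C[Mg]Br)
Why: Copper-catalysed Grignard opening of the epoxide by SN2 attack at its unsubstituted carbon C11 adds the vinyl group (C12) and leaves the C9–O bond intact, so the 9α configuration from step 10 is retained in the tertiary homoallylic alcohol.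

Step 12
Reactants: 20 9β-allyl-4,4,8α,10β-tetramethyl-5α-decalin-6β,9α-diol; 21 α-methylene-γ-butyrolactone (3 equiv)
Product: 22 (E)-3-[2-(6β,9α-dihydroxy-4,4,8α,10β-tetramethyl-5α-decalin-9β-yl)ethylidene]oxolan-2-one
Conditions: second-generation Hoveyda–Grubbs catalyst (5 mol %), CH2Cl2, 40 °C
Reagents that add atoms: none
Why: Olefin cross-metathesis between the unhindered terminal alkene of 20 and the 1,1-disubstituted alkene of the lactone joins C12 to C13 with loss of ethene, and the geometry of the new alkene is of no consequence because the double bond is moved in step 13.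

Step 13
Reactants: 22 (E)-alkylidene lactone
Product: 23 3-[2-(6β,9α-dihydroxy-4,4,8α,10β-tetramethyl-5α-decalin-9β-yl)ethyl]furan-2(5H)-one (6β,9α-dihydroxylabd-13-en-16,15-olide)
Conditions: RhCl3·3H2O (10 mol %), EtOH, 80 °C
Reagents that add atoms: none
Why: Rhodium hydride catalysed double-bond migration (addition and elimination of Rh–H) shifts the exocyclic C12=C13 bond into the ring to give the more stable endocyclic 2(5H)-furanone, with no stereocentre involved.

Step 14
Reactants: 23 6β,9α-dihydroxylabd-13-en-16,15-olide
Product: 24 6β-acetoxy-9α-hydroxylabd-13-en-16,15-olide (target)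
Conditions: Ac2O, DMAP, pyridine, 40 °C
Reagents that add atoms: acetic anhydride (CC(=O)OC(C)=O)
Why: DMAP-catalysed acylation esterifies the secondary 6β-hydroxyl while the tertiary, more hindered 9α-hydroxyl does not react, which gives the target.

**Compound list**

1 | 2,2,6-trimethylcyclohexan-1-one | CC1CCCC(C)(C)C1=O | starting material
2 | allyl chloroformate | C=CCOC(Cl)=O | starting material
3 | lithium 2,6,6-trimethylcyclohex-1-en-1-olate | [Li]OC1=C(C)CCCC1(C)C | intermediate (not isolated)
4 | allyl 2,6,6-trimethylcyclohex-1-en-1-yl carbonate | C=CCOC(=O)OC1=C(C)CCCC1(C)C | intermediate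
5 | (R)-2-allyl-2,6,6-trimethylcyclohexan-1-one | C=CC[C@@]1(C)CCCC(C)(C)C1=O | intermediate
6 | (R)-2,2,6-trimethyl-6-[(E)-prop-1-enyl]cyclohexan-1-one | C/C=C/[C@@]1(C)CCCC(C)(C)C1=O | intermediate
7 | 3-methyl-5-[(1R)-1,3,3-trimethyl-2-oxocyclohexyl]-1,2,4-trioxolane (ozonide of 6) | CC1OOC(O1)[C@@]2(C)CCCC(C)(C)C2=O | intermediate (not isolated)
8 | (R)-1,3,3-trimethyl-2-oxocyclohexane-1-carbaldehyde | O=C[C@@]1(C)CCCC(C)(C)C1=O | intermediate
9 | 3-bromobutanenitrile (racemic) | CC(Br)CC#N | starting material
10 | (1-cyanopropan-2-yl)samarium diiodide | CC(CC#N)[Sm](I)I | intermediate (not isolated)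
11 | 4-hydroxy-3-methyl-4-[(1R)-1,3,3-trimethyl-2-oxocyclohexyl]butanenitrile (mixture at C8/C9) | N#CCC(C)C(O)[C@@]1(C)CCCC(C)(C)C1=O | intermediate (not isolated)
12 | 6-imino-4,4,8,10β-tetramethyldecalin-5,9-diol (mixture at C5/C8/C9) | N=C1CC(C)C(O)[C@@]2(C)CCCC(C)(C)C12O | intermediate (not isolated)
13 | 5,9-dihydroxy-4,4,8,10β-tetramethyldecalin-6-one (mixture at C5/C8/C9) | O=C1CC(C)C(O)[C@@]2(C)CCCC(C)(C)C12O | intermediate
14 | 9-hydroxy-4,4,8,10β-tetramethyldecalin-6-one (mixture at C5/C8/C9) | O=C1CC(C)C(O)[C@@]2(C)CCCC(C)(C)C12 | intermediate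
15 | 4,4,8,10β-tetramethyldecalin-6,9-dione (mixture at C5/C8) | O=C1CC(C)C(=O)[C@@]2(C)CCCC(C)(C)C12 | intermediate (not isolated)
16 | 4,4,8α,10β-tetramethyl-5α-decalin-6,9-dione | O=C1C[C@@H](C)C(=O)[C@@]2(C)CCCC(C)(C)[C@H]12 | intermediate
17 | 6β-hydroxy-4,4,8α,10β-tetramethyl-5α-decalin-9-one | O[C@@H]1C[C@@H](C)C(=O)[C@@]2(C)CCCC(C)(C)[C@H]12 | intermediate
18 | 4,4,8α,10β-tetramethyl-9-methylene-5α-decalin-6β-ol | O[C@@H]1C[C@@H](C)C(=C)[C@@]2(C)CCCC(C)(C)[C@H]12 | intermediate
19 | 9α,11-epoxide of 18 (spiro-oxirane, oxygen α, C11 β) | O[C@@H]1C[C@@H](C)[C@]3(CO3)[C@@]2(C)CCCC(C)(C)[C@H]12 | intermediate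
20 | 9β-allyl-4,4,8α,10β-tetramethyl-5α-decalin-6β,9α-diol | O[C@@H]1C[C@@H](C)[C@](O)(CC=C)[C@@]2(C)CCCC(C)(C)[C@H]12 | intermediate
21 | α-methylene-γ-butyrolactone (3-methylideneoxolan-2-one) | C=C1CCOC1=O | starting material
22 | (E)-3-[2-(6β,9α-dihydroxy-4,4,8α,10β-tetramethyl-5α-decalin-9β-yl)ethylidene]oxolan-2-one | O[C@@H]1C[C@@H](C)[C@](O)(C/C=C3\CCOC3=O)[C@@]2(C)CCCC(C)(C)[C@H]12 | intermediate
23 | 6β,9α-dihydroxylabd-13-en-16,15-olide | O[C@@H]1C[C@@H](C)[C@](O)(CCC3=CCOC3=O)[C@@]2(C)CCCC(C)(C)[C@H]12 | intermediate
24 | 6β-acetoxy-9α-hydroxylabd-13-en-16,15-olide | CC(=O)O[C@@H]1C[C@@H](C)[C@](O)(CCC2=CCOC2=O)[C@@]2(C)CCCC(C)(C)[C@H]12 | target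

**Count**

Total steps: 14. Longest linear sequence: 14 steps (1 to 24).

**Steps most likely to fail**

Step 5. The samarium aldolate of 11 may fragment by retro-aldol cleavage of C9–C10 before the second reduction, or the hindered C5 ketyl may be reduced further instead of adding to the nitrile. The fallback uses known reactions, sets out from 8 and comes back at 15. Indium-mediated Barbier crotylation of 8 with crotyl bromide in aqueous THF (the alkoxide is protonated at once) should give the branched homoallylic alcohol 6-(1-hydroxy-2-methylbut-3-enyl)-2,2,6-trimethylcyclohexanone F1, which holds the C8–C9 bond. Hydroboration of its terminal alkene with 9-BBN and oxidation with NaBO3 should give the keto diol 6-(1,4-dihydroxy-2-methylbutyl)-2,2,6-trimethylcyclohexanone F2. Swern oxidation of both hydroxyls should give the diketo aldehyde 3-methyl-4-oxo-4-(1,3,3-trimethyl-2-oxocyclohexyl)butanal F3. An intramolecular aldehyde–ketone benzoin reaction catalysed by an N-heterocyclic carbene (triazolium precatalyst, DBU) should then close ring B through the C5–C6 bond to the tertiary ketol 5-hydroxy-4,4,8,10β-tetramethyldecalin-6,9-dione F4. SmI2 in THF/MeOH, as in step 6, removes the C5 hydroxyl and gives the dione mixture 15, which the methoxide stage of step 7 turns into 16.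

Step 9. The ylide may act only as a base (enolization toward C8) or fail to add at the carbonyl wedged between the quaternary C10 and C8. The fallback sets out from 17 and comes back at 18. The weakly basic cerium reagent made from Me3SiCH2Li and CeCl3 (excess, THF, −78 → 0 °C) should add to the C9 carbonyl to give the β-hydroxysilane 9-[(trimethylsilyl)methyl]-4,4,8α,10β-tetramethyl-5α-decalin-6β,9-diol F5. Peterson elimination with KH in THF then gives 18.

Step 8. Site selectivity may be lost (hydride also adds at C9), or facial selectivity at C6 may be poor. The fallback sets out from 16 and comes back at 18; it tells the two carbonyls apart by ketalization instead of by reduction rate. Ethylene glycol and TsOH (benzene, water removal) should ketalize the less hindered C6 carbonyl to 6,6-ethylenedioxy-4,4,8α,10β-tetramethyl-5α-decalin-9-one F6. Wittig methylenation as in step 9 should give 6,6-ethylenedioxy-4,4,8α,10β-tetramethyl-9-methylene-5α-decalin F7. PPTS in wet acetone should free 4,4,8α,10β-tetramethyl-9-methylene-5α-decalin-6-one F8, in which NaBH4 has only the C6 carbonyl to reduce and should give 18.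

**Further compounds**

F1 | step 5 | 6-(1-hydroxy-2-methylbut-3-enyl)-2,2,6-trimethylcyclohexanone (C10 as in 8) | C=CC(C)C(O)[C@@]1(C)CCCC(C)(C)C1=O
F2 | step 5 | 6-(1,4-dihydroxy-2-methylbutyl)-2,2,6-trimethylcyclohexanone (C10 as in 8) | OCCC(C)C(O)[C@@]1(C)CCCC(C)(C)C1=O
F3 | step 5 | 3-methyl-4-oxo-4-(1,3,3-trimethyl-2-oxocyclohexyl)butanal (C10 as in 8) | O=CCC(C)C(=O)[C@@]1(C)CCCC(C)(C)C1=O
F4 | step 5 | 5-hydroxy-4,4,8,10β-tetramethyldecalin-6,9-dione | O=C1CC(C)C(=O)[C@@]2(C)CCCC(C)(C)C12O
F5 | step 9 | 9-[(trimethylsilyl)methyl]-4,4,8α,10β-tetramethyl-5α-decalin-6β,9-diol | O[C@@H]1C[C@@H](C)C(O)(C[Si](C)(C)C)[C@@]2(C)CCCC(C)(C)[C@H]12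
F6 | step 8 | 6,6-ethylenedioxy-4,4,8α,10β-tetramethyl-5α-decalin-9-one | C14(OCCO4)C[C@@H](C)C(=O)[C@@]2(C)CCCC(C)(C)[C@H]12
F7 | step 8 | 6,6-ethylenedioxy-4,4,8α,10β-tetramethyl-9-methylene-5α-decalin | C14(OCCO4)C[C@@H](C)C(=C)[C@@]2(C)CCCC(C)(C)[C@H]12
F8 | step 8 | 4,4,8α,10β-tetramethyl-9-methylene-5α-decalin-6-one | O=C1C[C@@H](C)C(=C)[C@@]2(C)CCCC(C)(C)[C@H]12
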